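## Retrosynthetic overview

1. Target ⇐ 2,5-dimethoxyquinone (hydrolysis of the methoxy group next to the alkyl group) ⇐ tetramethoxyaryl decalinol (oxidative demethylation).
2. Decalinol ⇐ acyclic (6Z,10E)-triene in one flask: proton-initiated chair–chair bicyclisation (ring A, then ring B) → C8 cation → 1,2-H, 1,2-arylmethyl, 1,2-H shifts → water capture at C5. All four stereocentres arise here.
3. The arylmethyl group sits on the central olefin, so it (not a methyl) migrates C10→C9. This gives 9β-CH2Ar/9α-Me, the C9 configuration of the target.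
4. Triene ⇐ 2,3,5,6-tetramethoxyphenyllithium + allylic bromide ⇐ Z-hydroxymethyl olefin from a β-oxido-ylide three-component union (phosphonium salt, (E)-4-methylhex-4-enal, formaldehyde).
5. Aldehyde ⇐ Claisen rearrangement; phosphonium salt ⇐ ylide alkylation with homoprenyl bromide.

Notation: drimane-type locants are used for the decalin (C4 = CMe2, C5 = carbinol ring-fusion carbon, C8 = CHMe, C9 = quaternary carbon, C10 = ring-fusion CH, C11 = benzylic CH2). The target is 5β-OH, 10α-H (trans-decalin), 8β-Me, 9α-Me, 9β-CH2-quinone, i.e. (5R,8S,9S,10S) = (1S,2S,4aR,8aS) in naphthalene locants.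

Assumption: the enantiomer of the chiral acid in step 6 is the one that folds all-trans polyprenyl chains into the normal 5α-H/10β-substituent series (the sense that gives (−)-ambrox from (3E,7E)-homofarnesol); if the arylmethyl group reverses the sense, the antipodal acid is used.

## Route

Step 1
Reactants: 1 methyltriphenylphosphonium bromide; 2 5-bromo-2-methylpent-2-ene
Product: 4 (5-methylhex-4-en-1-yl)triphenylphosphonium bromide, via methylidenetriphenylphosphorane 3 (not isolated)
Conditions: n-BuLi, THF, 0 °C; then 2, −78 → 25 °C; salt collected by filtration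
Reagents that add atoms: none
Why: C-alkylation of a non-stabilised phosphorus ylide by a primary bromide (SN2) adds the homoprenyl unit in one operation, and the product salt is less acidic than 1 so it is not deprotonated by remaining ylide; no stereocentre is formed.

Step 2
Reactants: 5 3-methylbut-3-en-2-ol (racemic); 6 ethyl vinyl ether
Product: 8 (4E)-4-methylhex-4-enal, via 3-(ethenyloxy)-2-methylbut-1-ene 7 (not isolated)
Conditions: 6 (excess), Hg(OAc)2 (5 mol %), reflux; concentrate; PhMe, sealed tube, 140 °C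
Reagents that add atoms: none
Why: mercury-catalysed transvinylation followed by Claisen rearrangement through a chair transition state with the carbinol methyl equatorial gives the (E)-trisubstituted olefin (typically ≥93:7) and removes the racemic carbinol centre.

Step 3
Reactants: 4 (5-methylhex-4-en-1-yl)triphenylphosphonium bromide; 8 (4E)-4-methylhex-4-enal
Product: 12 (2Z,6E)-6-methyl-2-(4-methylpent-3-en-1-yl)octa-2,6-dien-1-ol, via ylide 9 (not isolated), via betaine 10 (not isolated), via β-oxido ylide 11 (not isolated)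
Conditions: n-BuLi, THF, 0 °C; 8, −78 °C; s-BuLi, −78 → −30 °C; (CH2O)n, 0 → 25 °C; H2O
Reagents that add atoms: paraformaldehyde (as formaldehyde) C=O
Why: Wittig–Schlosser β-oxido-ylide olefination (α-substitution plus carbonyl olefination), in which the lithiated betaine is hydroxymethylated and triphenylphosphine oxide is lost with the original betaine oxygen, places CH2OH cis to the aldehyde-derived chain and the two long chains trans, which is the (2Z) geometry needed for a trans ring fusion later.

Step 4
Reactants: 12 (2Z,6E)-6-methyl-2-(4-methylpent-3-en-1-yl)octa-2,6-dien-1-ol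
Product: 13 (6Z,10E)-6-(bromomethyl)-2,10-dimethyldodeca-2,6,10-triene
Conditions: CBr4, PPh3, CH2Cl2, −20 → 0 °C
Reagents that add atoms: tetrabromomethane BrC(Br)(Br)Br
Why: Appel bromination (SN2 on the alkoxyphosphonium salt at the primary allylic carbon) runs cold and neutral, so neither allylic transposition nor olefin isomerisation occurs.

Step 5
Reactants: 13 (6Z,10E)-6-(bromomethyl)-2,10-dimethyldodeca-2,6,10-triene; 14 1,2,4,5-tetramethoxybenzene
Product: 16 1,2,4,5-tetramethoxy-3-[(2Z,6E)-6-methyl-2-(4-methylpent-3-en-1-yl)octa-2,6-dien-1-yl]benzene, via aryllithium 15 (not isolated)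
Conditions: 14, n-BuLi, TMEDA, THF, 0 °C; then 13, −78 → 0 °C
Reagents that add atoms: none
Why: directed ortho-lithiation between two methoxy groups followed by SN2 alkylation at the unhindered primary allylic CH2 (SN2' attack at the substituted olefinic carbon is disfavoured) joins arene and chain with both olefin geometries intact.

Step 6
Reactants: 16 1,2,4,5-tetramethoxy-3-[(2Z,6E)-6-methyl-2-(4-methylpent-3-en-1-yl)octa-2,6-dien-1-yl]benzene
Product: 21 (1S,2S,4aR,8aS)-1,2,5,5-tetramethyl-1-[(2,3,5,6-tetramethoxyphenyl)methyl]octahydronaphthalen-4a(2H)-ol, via C8 cation 17 (not isolated), via C9 cation 18 (not isolated), via C10 cation 19 (not isolated), via C5 cation 20 (not isolated)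
Conditions: chiral confined imidodiphosphorimidate (IDPi) Brønsted acid (BINOL-derived, N-triflyl, 5 mol %), H2O (2 equiv), (CF3)2CHOH/CH2Cl2 1:1, 0.01 M, −20 °C; Et3N quench
Reagents that add atoms: water O
Why: Proposed new method: the confined chiral acid protonates the terminal isopropylidene olefin of the chair–chair folded chain and anti addition across the (6Z) and (10E) olefins closes ring A then ring B to the trans-fused C8 cation 17 (10β-CH2Ar axial, 5α-H, 9α-H), relief of the 1,3-diaxial CH2Ar/4β-Me strain then drives three suprafacial antiperiplanar shifts (9α-H to C8 setting 8β-Me, the axial electron-rich arylmethyl group from C10 to the β-face of C9 setting 9β-CH2Ar/9α-Me, 5α-H to C10 setting 10α-H), and water adds axially to the β-lobe of cation 20 anti to the departed hydrogen to give the trans-fused 5β-ol, with Friedel–Crafts termination excluded because both aryl ortho positions carry methoxy groups and absolute configuration fixed by the catalyst in the first C–C bond formation; the closest known reactions are IDPi-catalysed enantioselective proton-initiated polyene cyclisation in fluorinated alcohols, BF3·OEt2-induced 1,2-H/1,2-alkyl rearrangement of drimane C8 cations and water-terminated cation–olefin cyclisations.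

Step 7
Reactants: 21 (1S,2S,4aR,8aS)-1,2,5,5-tetramethyl-1-[(2,3,5,6-tetramethoxyphenyl)methyl]octahydronaphthalen-4a(2H)-ol
Product: 22 3-{[(1S,2S,4aR,8aS)-4a-hydroxy-1,2,5,5-tetramethyldecahydronaphthalen-1-yl]methyl}-2,5-dimethoxycyclohexa-2,5-diene-1,4-dione
Conditions: (NH4)2Ce(NO3)6 (2.5 equiv), MeCN/H2O 2:1, 0 °C, 15 min
Reagents that add atoms: water O
Why: oxidative demethylation by tetravalent cerium (arene radical cation, ipso attack of water, loss of methanol) converts either symmetry-equivalent para-dimethoxy pair into the same 2,5-dimethoxy-1,4-benzoquinone far faster than the tertiary alcohol reacts, and no stereocentre is touched.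

Step 8
Reactants: 22 3-{[(1S,2S,4aR,8aS)-4a-hydroxy-1,2,5,5-tetramethyldecahydronaphthalen-1-yl]methyl}-2,5-dimethoxycyclohexa-2,5-diene-1,4-dione
Product: 24 2-hydroxy-3-{[(1S,2S,4aR,8aS)-4a-hydroxy-1,2,5,5-tetramethyldecahydronaphthalen-1-yl]methyl}-5-methoxycyclohexa-2,5-diene-1,4-dione (target), via potassium quinonolate 23 (not isolated)
Conditions: KOH (2 M aq.), MeOH, 25 °C; then 1 M HCl to pH 3
Reagents that add atoms: potassium hydroxide [K+].[OH-]
Why: addition–elimination of hydroxide at the vinylogous ester carbon flanked by the alkyl group (its methoxy is twisted out of conjugation and is the more electrophilic) gives a vinylogous carboxylate that resists further attack, the regiochemistry established for 3-alkyl-2,5-dimethoxybenzoquinones, and the stereocentres are untouched.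

## Compound list

1 | methyltriphenylphosphonium bromide | C[P+](c1ccccc1)(c1ccccc1)c1ccccc1.[Br-] | starting material
2 | 5-bromo-2-methylpent-2-ene | CC(C)=CCCBr | starting material
3 | methylidenetriphenyl-λ5-phosphane (ylide) | C=P(c1ccccc1)(c1ccccc1)c1ccccc1 | intermediate
4 | (5-methylhex-4-en-1-yl)triphenylphosphonium bromide | CC(C)=CCCC[P+](c1ccccc1)(c1ccccc1)c1ccccc1.[Br-] | intermediate
5 | 3-methylbut-3-en-2-ol (racemic) | CC(O)C(C)=C | starting material
6 | ethyl vinyl ether | C=COCC | starting material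
7 | 3-(ethenyloxy)-2-methylbut-1-ene | C=COC(C)C(C)=C | intermediate
8 | (4E)-4-methylhex-4-enal | C/C=C(\C)CCC=O | intermediate
9 | (5-methylhex-4-en-1-ylidene)triphenyl-λ5-phosphane (ylide) | CC(C)=CCCC=P(c1ccccc1)(c1ccccc1)c1ccccc1 | intermediate
10 | (2E)-3,11-dimethyl-7-(triphenylphosphaniumyl)dodeca-2,10-dien-6-olate, LiBr adduct (betaine; diastereomer mixture at C6/C7) | C/C=C(\C)CCC([O-])C(CCC=C(C)C)[P+](c1ccccc1)(c1ccccc1)c1ccccc1.[Li+].[Br-] | intermediate
11 | lithium (2E)-3,11-dimethyl-7-(triphenyl-λ5-phosphanylidene)dodeca-2,10-dien-6-olate (β-oxido ylide) | C/C=C(\C)CCC([O-])C(CCC=C(C)C)=P(c1ccccc1)(c1ccccc1)c1ccccc1.[Li+] | intermediate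
12 | (2Z,6E)-6-methyl-2-(4-methylpent-3-en-1-yl)octa-2,6-dien-1-ol | OC/C(CCC=C(C)C)=C\CC/C(C)=C/C | intermediate
13 | (6Z,10E)-6-(bromomethyl)-2,10-dimethyldodeca-2,6,10-triene | BrC/C(CCC=C(C)C)=C\CC/C(C)=C/C | intermediate
14 | 1,2,4,5-tetramethoxybenzene | COc1cc(OC)c(OC)cc1OC | starting material
15 | (2,3,5,6-tetramethoxyphenyl)lithium | [Li]c1c(OC)c(OC)cc(OC)c1OC | intermediate
16 | 1,2,4,5-tetramethoxy-3-[(2Z,6E)-6-methyl-2-(4-methylpent-3-en-1-yl)octa-2,6-dien-1-yl]benzene | COc1cc(OC)c(OC)c(C/C(CCC=C(C)C)=C\CC/C(C)=C/C)c1OC | intermediate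
17 | trans-fused bicyclic C8 carbocation (10β-arylmethyl, 5α-H, 9α-H, 9β-Me, 4,4-Me2, 8-Me; aryl = 2,3,5,6-tetramethoxyphenyl) | COc1cc(OC)c(OC)c(C[C@]23CCCC(C)(C)[C@@H]2CC[C+](C)[C@@H]3C)c1OC | intermediate
18 | C9 carbocation (8β-Me, 8α-H, 9-Me, 10β-arylmethyl, 5α-H) | COc1cc(OC)c(OC)c(C[C@]23CCCC(C)(C)[C@@H]2CC[C@H](C)[C+]3C)c1OC | intermediate
19 | C10 carbocation (8β-Me, 9α-Me, 9β-arylmethyl, 5α-H) | COc1cc(OC)c(OC)c(C[C@@]2(C)[C@@H](C)CC[C@@H]3[C+]2CCCC3(C)C)c1OC | intermediate
20 | C5 carbocation (8β-Me, 9α-Me, 9β-arylmethyl, 10α-H) | COc1cc(OC)c(OC)c(C[C@@]2(C)[C@@H](C)CC[C+]3[C@H]2CCCC3(C)C)c1OC | intermediate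
21 | (1S,2S,4aR,8aS)-1,2,5,5-tetramethyl-1-[(2,3,5,6-tetramethoxyphenyl)methyl]octahydronaphthalen-4a(2H)-ol | COc1cc(OC)c(OC)c(C[C@@]2(C)[C@@H](C)CC[C@@]3(O)[C@H]2CCCC3(C)C)c1OC | intermediate
22 | 3-{[(1S,2S,4aR,8aS)-4a-hydroxy-1,2,5,5-tetramethyldecahydronaphthalen-1-yl]methyl}-2,5-dimethoxycyclohexa-2,5-diene-1,4-dione | COC1=CC(=O)C(OC)=C(C[C@@]2(C)[C@@H](C)CC[C@@]3(O)[C@H]2CCCC3(C)C)C1=O | intermediate
23 | potassium salt (quinonolate) of 24 | COC1=CC(=O)C([O-])=C(C[C@@]2(C)[C@@H](C)CC[C@@]3(O)[C@H]2CCCC3(C)C)C1=O.[K+] | intermediate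
24 | 2-hydroxy-3-{[(1S,2S,4aR,8aS)-4a-hydroxy-1,2,5,5-tetramethyldecahydronaphthalen-1-yl]methyl}-5-methoxycyclohexa-2,5-diene-1,4-dione | COC1=CC(=O)C(O)=C(C[C@@]2(C)[C@@H](C)CC[C@@]3(O)[C@H]2CCCC3(C)C)C1=O | target

## Step count and risks

Total steps: 8. Longest linear sequence: 7 (steps 1, 3, 4, 5, 6, 7, 8; step 2 is the parallel branch).

Steps most likely to fail:

Step 6 (cascade with water capture). The risks are proton loss to olefins instead of hydration, capture at C10 instead of C5, a benzylic hydride shift at the monocyclic stage, and modest enantioselectivity. The fallback sets out from 16 and comes back at 21. The same acid-promoted bicyclisation and shift sequence is run without water (finished with BF3·OEt2 in CH2Cl2 at −40 °C if needed), so that it ends by proton loss to the tetrasubstituted olefin 1,2,4,5-tetramethoxy-3-{[(1S,2S)-1,2,5,5-tetramethyl-1,2,3,4,5,6,7,8-octahydronaphthalen-1-yl]methyl}benzene F1. Water is then added stepwise by oxymercuration (Hg(OAc)2, THF/H2O). Divalent mercury should take the α-face, anti to the β-arylmethyl group, and water should open the mercurinium ion trans-diaxially at C5, the ring-fusion carbon remote from the quaternary centre. This gives the 10α-(acetoxymercurio)-5β-ol F2. Demercuration with NaBH4/NaOH (C10 radical, hydrogen delivered to the open α-face) gives 21.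

Step 3 (β-oxido-ylide olefination). The risks are low yield and erosion of the Z-hydroxymethyl geometry. The fallback sets out from 8 (with 2) and comes back at 12. Commercial methyl bis(2,2,2-trifluoroethyl)phosphonoacetate is alkylated with 2 (NaH, DMF) to methyl 2-[bis(2,2,2-trifluoroethoxy)phosphoryl]-6-methylhept-5-enoate F3. Still–Gennari olefination of 8 (KN(SiMe3)2, 18-crown-6, THF, −78 °C) gives methyl (2Z,6E)-6-methyl-2-(4-methylpent-3-en-1-yl)octa-2,6-dienoate F4, with the ester cis to the aldehyde-derived chain. Reduction with i-Bu2AlH (CH2Cl2, −78 °C) gives 12.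

Step 8 (regioselective hydrolysis). The risks are hydrolysis of the wrong methoxy group or of both. The fallback sets out from 22 and comes back at 24. Both vinylogous esters are hydrolysed (aq. NaOH, dioxane, 50 °C; then HCl) to 2,5-dihydroxy-3-{[(1S,2S,4aR,8aS)-4a-hydroxy-1,2,5,5-tetramethyldecahydronaphthalen-1-yl]methyl}cyclohexa-2,5-diene-1,4-dione F5. The unhindered hydroxyl, the one not flanked by the alkyl group, is then mono-O-methylated with Me3SiCHN2 (1 equiv, MeOH/PhMe, 0 °C), the selectivity known for 3-alkyl-2,5-dihydroxybenzoquinones of the embelin type.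

## Further compounds

F1 | step 6 | 1,2,4,5-tetramethoxy-3-{[(1S,2S)-1,2,5,5-tetramethyl-1,2,3,4,5,6,7,8-octahydronaphthalen-1-yl]methyl}benzene | COc1cc(OC)c(OC)c(C[C@@]2(C)[C@@H](C)CCC3=C2CCCC3(C)C)c1OC
F2 | step 6 | 10α-(acetoxymercurio)-5β-hydroxy adduct of F1 (acetoxymercury on the ring-fusion carbon next to the quaternary centre, hydroxyl on the other ring-fusion carbon, trans) | COc1cc(OC)c(OC)c(C[C@@]2(C)[C@@H](C)CC[C@@]3(O)[C@@]2([Hg]OC(C)=O)CCCC3(C)C)c1OC
F3 | step 3 | methyl 2-[bis(2,2,2-trifluoroethoxy)phosphoryl]-6-methylhept-5-enoate (racemic) | COC(=O)C(CCC=C(C)C)P(=O)(OCC(F)(F)F)OCC(F)(F)F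
F4 | step 3 | methyl (2Z,6E)-6-methyl-2-(4-methylpent-3-en-1-yl)octa-2,6-dienoate | COC(=O)/C(CCC=C(C)C)=C\CC/C(C)=C/C
F5 | step 8 | 2,5-dihydroxy-3-{[(1S,2S,4aR,8aS)-4a-hydroxy-1,2,5,5-tetramethyldecahydronaphthalen-1-yl]methyl}cyclohexa-2,5-diene-1,4-dione | OC1=CC(=O)C(O)=C(C[C@@]2(C)[C@@H](C)CC[C@@]3(O)[C@H]2CCCC3(C)C)C1=O
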